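The C1=C10 alkene (guaiane numbering) joining the five- and seven-membered rings is read as the trace of a cation beside a former quaternary carbon. The hydroazulene is traced back to a trans-decalin with an angular C10 methyl and an equatorial C1 alcohol. Ionising its triflate lets the antiperiplanar C5–C10 bond migrate to C1: the six-membered ring C1–C5/C10 contracts to the cyclopentane C1–C5, the other ring grows to the cycloheptane, and loss of the C1 proton sets the alkene. C4, C5, C7 and C8 are set earlier on the decalin, built from yeast-desymmetrised 2-allyl-2-methylcyclohexane-1,3-dione by triflate coupling, ring-closing metathesis, conjugate borylation and hydroxyl-directed hydrogenation. The ferulate is attached last.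

Key step: step 13

Remark: decalins are numbered as eudesmanes and hydroazulenes as guaianes, so every carbon keeps its number through the key step (C1 carbinol, C4 secondary-methyl carbon, C5 ring-fusion CH, C7 ester carbon, C8 boron/oxygen carbon, C10 methyl-bearing carbon, C11 ester/carbinol carbon). α/β refer to the usual drawing with the C10 methyl β. Bpin = 4,4,5,5-tetramethyl-1,3,2-dioxaborolan-2-yl. In this numbering the target is (4S,5S,7S,8S)-configured.

Step 1
Reactants: 1 2-methylcyclohexane-1,3-dione; 2 3-bromoprop-1-ene (allyl bromide)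
Product: 3 2-methyl-2-(prop-2-en-1-yl)cyclohexane-1,3-dione
Conditions: NaOH (1 M aq), rt
Reagents that add atoms: none
Why: C-alkylation of the cyclic 1,3-dione enolate with an allylic bromide (enolate alkylation); the product is prochiral, so no stereocentre is set.

Step 2
Reactants: 3 2-methyl-2-(prop-2-en-1-yl)cyclohexane-1,3-dione
Product: 4 (2S,3S)-3-hydroxy-2-methyl-2-(prop-2-en-1-yl)cyclohexan-1-one (hydroxyl cis to allyl)
Conditions: baker's yeast (Saccharomyces cerevisiae), sucrose, H2O, 30 °C
Reagents that add atoms: none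
Why: Enzymatic carbonyl reduction desymmetrises the prochiral dione, a well-established reaction type for 2,2-disubstituted cyclohexane-1,3-diones; hydride delivery to one enantiotopic carbonyl, anti to the larger allyl group, sets the quaternary centre (future C10) and the (S)-carbinol (future C1).

Step 3
Reactants: 4 (2S,3S)-3-hydroxy-2-methyl-2-(prop-2-en-1-yl)cyclohexan-1-one
Product: 5 (2S,3S)-2-methyl-2-(prop-2-en-1-yl)-3-(triethylsilyloxy)cyclohexan-1-one
Conditions: Et3SiCl, imidazole, DMF, rt
Reagents that add atoms: chlorotriethylsilane, CC[Si](CC)(CC)Cl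
Why: Silylation protects the β-hydroxy ketone against retro-aldol cleavage under the enolate conditions that follow; no stereocentre changes.

Step 4
Reactants: 5 (2S,3S)-2-methyl-2-(prop-2-en-1-yl)-3-(triethylsilyloxy)cyclohexan-1-one
Product: 6 (2S,3S)-2,6-dimethyl-2-(prop-2-en-1-yl)-3-(triethylsilyloxy)cyclohexan-1-one (mixture of C6 epimers)
Conditions: LiN(i-Pr)2, THF, −78 °C; then MeI, −78 → 0 °C
Reagents that add atoms: iodomethane, CI
Why: Kinetic lithium enolate alkylation; the ketone can enolise only toward the future C4 because the other α-carbon is quaternary, and the new centre need not be controlled because it becomes sp2 in step 5.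

Step 5
Reactants: 6 (2S,3S)-2,6-dimethyl-2-(prop-2-en-1-yl)-3-(triethylsilyloxy)cyclohexan-1-one
Product: 7 (5S,6S)-2,6-dimethyl-6-(prop-2-en-1-yl)-5-(triethylsilyloxy)cyclohex-1-en-1-yl trifluoromethanesulfonate
Conditions: KN(SiMe3)2, THF, −78 → 0 °C; then PhNTf2
Reagents that add atoms: N-phenylbis(trifluoromethanesulfonimide), O=S(=O)(N(c1ccccc1)S(=O)(=O)C(F)(F)F)C(F)(F)F
Why: O-triflation of the only possible (tetrasubstituted) enolate, as for 2,2,6-trialkylcyclohexanones, defines the position of the future C4=C5 double bond.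

Step 6
Reactants: 7 the alkenyl triflate; 8 methyl 2-(bromomethyl)prop-2-enoate
Product: 9 methyl 2-{[(5S,6R)-2,6-dimethyl-6-(prop-2-en-1-yl)-5-(triethylsilyloxy)cyclohex-1-en-1-yl]methyl}prop-2-enoate (centres as in 7; the descriptor changes by priority only)
Conditions: 8, Zn dust, THF, 0 °C (allylzinc bromide formed in situ); then 7, Pd(PPh3)4 (5 mol %), THF/NMP, 40 °C
Reagents that add atoms: none
Why: Negishi cross-coupling at zerovalent palladium joins the alkenyl triflate to the allylic zinc reagent and forms the C5–C6 bond; the allyl unit is constitutionally symmetric, so no regioisomer arises and no stereocentre is touched.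

Step 7
Reactants: 9 the triene ester
Product: 10 methyl 1α-(triethylsilyloxy)-12,13-dinoreudesma-4,7-dien-11-oate
Conditions: second-generation Grubbs catalyst (5 mol %), CH2Cl2, 40 °C
Reagents that add atoms: none
Why: Ring-closing metathesis between the allyl group and the 1,1-disubstituted acrylate closes ring B as a cyclohexene-1-carboxylate; the tetrasubstituted C4=C5 alkene is inert to the catalyst.

Step 8
Reactants: 10 methyl 1α-(triethylsilyloxy)-12,13-dinoreudesma-4,7-dien-11-oate
Product: 11 methyl 8α-Bpin-1α-(triethylsilyloxy)-7αH-12,13-dinoreudesm-4-en-11-oate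
Conditions: B2pin2, CuCl (5 mol %), Xantphos (5 mol %), NaOt-Bu (10 mol %), MeOH (2 equiv), THF, rt; then NaOMe (cat.), MeOH, rt
Reagents that add atoms: bis(pinacolato)diboron, CC1(C)OB(OC1(C)C)B1OC(C)(C)C(C)(C)O1
Why: Copper-catalysed conjugate borylation of the enoate should add boron to C8 on the α face, anti to the axial C10 methyl (1,3-diaxial shielding of the β face); the C7 ester equilibrates through its enolate to the equatorial β position, giving the trans 7,8 pattern with the boronate as a masked C8 hydroxyl.

Step 9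
Reactants: 11 the silyl ether boronate
Product: 12 methyl 1α-hydroxy-8α-Bpin-7αH-12,13-dinoreudesm-4-en-11-oate
Conditions: PPTS, MeOH, rt
Reagents that add atoms: none
Why: Mild acid-catalysed methanolysis cleaves the triethylsilyl ether while the pinacol boronate, the ester and the alkene are untouched.

Step 10
Reactants: 12 the homoallylic alcohol
Product: 13 methyl 1α-hydroxy-8α-Bpin-4αH,5αH,7αH-12,13-dinoreudesman-11-oate (trans-decalin, 4β-methyl)
Conditions: [Ir(cod)(PCy3)(py)]PF6 (5–10 mol %), H2 (1–4 atm), CH2Cl2, rt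
Reagents that add atoms: none
Why: Hydroxyl-directed homogeneous hydrogenation: the cationic iridium complex binds the pseudo-axial 1α-hydroxyl and adds H2 syn to the α face of the tetrasubstituted alkene, setting C5 (trans ring fusion) and C4 together, while the axial C10 methyl blocks the other face.

Step 11
Reactants: 13 the 1α-alcohol
Product: 14 methyl 1-oxo-8α-Bpin-4αH,5αH,7αH-12,13-dinoreudesman-11-oate
Conditions: Dess–Martin periodinane, NaHCO3, CH2Cl2, rt
Reagents that add atoms: none
Why: Dess–Martin oxidation removes the C1 stereocentre after it has served as directing group, so that it can be re-set; boronate and ester are inert.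

Step 12
Reactants: 14 the C1 ketone
Product: 15 methyl 1β-hydroxy-8α-Bpin-4αH,5αH,7αH-12,13-dinoreudesman-11-oate
Conditions: NaBH4, MeOH/THF, −20 → 0 °C
Reagents that add atoms: none
Why: Borohydride reduction, chemoselective over the ester; axial attack from the α face, away from the angular C10 methyl, should give the equatorial 1β-alcohol (net inversion of C1).

Step 13
Reactants: 15 the equatorial 1β-alcohol
Product: 17 methyl 8α-Bpin-4αH,5αH,7αH-12,13-dinorguai-1(10)-en-11-oate, via 1β-triflate 16 (not isolated)
Conditions: Tf2O, 2,6-di-tert-butyl-4-methylpyridine, CH2Cl2, −78 → 0 °C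
Reagents that add atoms: none
Why: O-triflation gives 16, whose equatorial C1–O bond is antiperiplanar to the C5–C10 ring bond, so ionisation is assisted by a Wagner–Meerwein 1,2-shift of C5 from C10 to C1, and the tertiary C10 cation then loses the C1 proton to give the tetrasubstituted C1=C10 alkene. The closest known reaction type is the solvolytic rearrangement of 10-methyl-decal-1-yl sulfonates to hydroazulenes, together with the ring-A contraction of triterpenoid 3β-alcohols. No ring is closed by cyclisation: ring A (C1–C5, C10) contracts to the cyclopentane C1–C5 and ring B expands to the cycloheptane C1, C5–C10 in one suprafacial shift. No stereocentre is created: C5 migrates with retention, C4, C7 and C8 are untouched, and C1 and C10 become sp2, so their earlier configurations only had to serve the alignment. The step needs migration of C5 rather than of the methyl group, C9 or C3; the trans-decalin chair secures this, because an equatorial leaving group is anti only to ring bonds and C3 migration would give a primary cation, and relief of the 1,3-diaxial C4/C10 methyl strain adds driving force. It also needs proton loss toward C1, which is favoured as the most substituted alkene, with the hindered pyridine base suppressing acid-mediated drift of the double bond.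

Step 14
Reactants: 17 the guaiene boronate ester
Product: 19 (4S,5S,7S,8S)-guai-1(10)-ene-8,11-diol, via boronate carbinol 18 (not isolated)
Conditions: MeMgBr (excess), CeCl3, THF, −78 → 0 °C; then NaOH (3 M aq), H2O2 (30 %), 0 °C → rt
Reagents that add atoms: methylmagnesium bromide, C[Mg]Br; hydrogen peroxide, OO
Why: Double Grignard addition converts the methyl ester into the tertiary carbinol (CeCl3 suppresses enolisation), and alkaline peroxide then oxidises the C–B bond of the boronate complex with retention, unveiling the 8α-hydroxyl.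

Step 15
Reactants: 19 the 8,11-diol; 20 (E)-3-(4-acetoxy-3-methoxyphenyl)prop-2-enoic acid (O-acetylferulic acid)
Product: 21 (4S,5S,7S,8S)-11-hydroxyguai-1(10)-en-8-yl (E)-3-(4-acetoxy-3-methoxyphenyl)prop-2-enoate
Conditions: EDC·HCl, DMAP, CH2Cl2, rt
Reagents that add atoms: none
Why: Carbodiimide (Steglich) esterification should acylate the secondary C8 hydroxyl selectively over the tertiary C11 hydroxyl; the E alkene of the acid is retained and no stereocentre is touched.

Step 16
Reactants: 21 the O-acetylferulate
Product: 22 (4S,5S,7S,8S)-11-hydroxyguai-1(10)-en-8-yl (E)-3-(4-hydroxy-3-methoxyphenyl)prop-2-enoate (target)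
Conditions: pyrrolidine, CH2Cl2, 0 °C → rt
Reagents that add atoms: none
Why: Aminolysis cleaves the activated aryl acetate much faster than the cinnamate ester and releases the phenol.

Compound list
1 | 2-methylcyclohexane-1,3-dione | CC1C(=O)CCCC1=O | starting material
2 | 3-bromoprop-1-ene (allyl bromide) | C=CCBr | starting material
3 | 2-methyl-2-(prop-2-en-1-yl)cyclohexane-1,3-dione | C=CCC1(C)C(=O)CCCC1=O | intermediate
4 | (2S,3S)-3-hydroxy-2-methyl-2-(prop-2-en-1-yl)cyclohexan-1-one | C=CC[C@@]1(C)[C@@H](O)CCCC1=O | intermediate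
5 | (2S,3S)-2-methyl-2-(prop-2-en-1-yl)-3-(triethylsilyloxy)cyclohexan-1-one | C=CC[C@@]1(C)[C@@H](O[Si](CC)(CC)CC)CCCC1=O | intermediate
6 | (2S,3S)-2,6-dimethyl-2-(prop-2-en-1-yl)-3-(triethylsilyloxy)cyclohexan-1-one, C6 epimers | C=CC[C@@]1(C)[C@@H](O[Si](CC)(CC)CC)CCC(C)C1=O | intermediate
7 | (5S,6S)-2,6-dimethyl-6-(prop-2-en-1-yl)-5-(triethylsilyloxy)cyclohex-1-en-1-yl trifluoromethanesulfonate | C=CC[C@@]1(C)[C@@H](O[Si](CC)(CC)CC)CCC(C)=C1OS(=O)(=O)C(F)(F)F | intermediate
8 | methyl 2-(bromomethyl)prop-2-enoate | C=C(CBr)C(=O)OC | starting material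
9 | methyl 2-{[(5S,6R)-2,6-dimethyl-6-(prop-2-en-1-yl)-5-(triethylsilyloxy)cyclohex-1-en-1-yl]methyl}prop-2-enoate | C=CC[C@@]1(C)[C@@H](O[Si](CC)(CC)CC)CCC(C)=C1CC(=C)C(=O)OC | intermediate
10 | methyl 1α-(triethylsilyloxy)-12,13-dinoreudesma-4,7-dien-11-oate | CC1=C2CC(C(=O)OC)=CC[C@@]2(C)[C@@H](O[Si](CC)(CC)CC)CC1 | intermediate
11 | methyl 8α-Bpin-1α-(triethylsilyloxy)-7αH-12,13-dinoreudesm-4-en-11-oate | CC1=C2C[C@H](C(=O)OC)[C@@H](B3OC(C)(C)C(C)(C)O3)C[C@@]2(C)[C@@H](O[Si](CC)(CC)CC)CC1 | intermediate
12 | methyl 1α-hydroxy-8α-Bpin-7αH-12,13-dinoreudesm-4-en-11-oate | CC1=C2C[C@H](C(=O)OC)[C@@H](B3OC(C)(C)C(C)(C)O3)C[C@@]2(C)[C@@H](O)CC1 | intermediate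
13 | methyl 1α-hydroxy-8α-Bpin-4αH,5αH,7αH-12,13-dinoreudesman-11-oate | O[C@H]1CC[C@H](C)[C@@H]2C[C@H](C(=O)OC)[C@@H](B3OC(C)(C)C(C)(C)O3)C[C@@]12C | intermediate
14 | methyl 1-oxo-8α-Bpin-4αH,5αH,7αH-12,13-dinoreudesman-11-oate | O=C1CC[C@H](C)[C@@H]2C[C@H](C(=O)OC)[C@@H](B3OC(C)(C)C(C)(C)O3)C[C@@]12C | intermediate
15 | methyl 1β-hydroxy-8α-Bpin-4αH,5αH,7αH-12,13-dinoreudesman-11-oate | O[C@@H]1CC[C@H](C)[C@@H]2C[C@H](C(=O)OC)[C@@H](B3OC(C)(C)C(C)(C)O3)C[C@@]12C | intermediate
16 | methyl 8α-Bpin-1β-(trifluoromethylsulfonyloxy)-4αH,5αH,7αH-12,13-dinoreudesman-11-oate (not isolated) | O=S(=O)(O[C@@H]1CC[C@H](C)[C@@H]2C[C@H](C(=O)OC)[C@@H](B3OC(C)(C)C(C)(C)O3)C[C@@]12C)C(F)(F)F | intermediate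
17 | methyl 8α-Bpin-4αH,5αH,7αH-12,13-dinorguai-1(10)-en-11-oate (C4, C5, C7, C8 arranged as in 22) | CC1(C)OB(OC1(C)C)[C@H]1CC(C)=C2CC[C@H](C)[C@@H]2C[C@@H]1C(=O)OC | intermediate
18 | 8α-Bpin-4αH,5αH,7αH-guai-1(10)-en-11-ol (present as its magnesium alkoxide/borate complex, not isolated) | CC1(C)OB(OC1(C)C)[C@H]1CC(C)=C2CC[C@H](C)[C@@H]2C[C@@H]1C(C)(C)O | intermediate
19 | (4S,5S,7S,8S)-guai-1(10)-ene-8,11-diol | O[C@H]1CC(C)=C2CC[C@H](C)[C@@H]2C[C@@H]1C(C)(C)O | intermediate
20 | (E)-3-(4-acetoxy-3-methoxyphenyl)prop-2-enoic acid | COc1cc(/C=C/C(=O)O)ccc1OC(C)=O | starting material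
21 | (4S,5S,7S,8S)-11-hydroxyguai-1(10)-en-8-yl (E)-3-(4-acetoxy-3-methoxyphenyl)prop-2-enoate | COc1cc(/C=C/C(=O)O[C@H]2CC(C)=C3CC[C@H](C)[C@@H]3C[C@@H]2C(C)(C)O)ccc1OC(C)=O | intermediate
22 | (4S,5S,7S,8S)-11-hydroxyguai-1(10)-en-8-yl (E)-3-(4-hydroxy-3-methoxyphenyl)prop-2-enoate | COc1cc(/C=C/C(=O)O[C@H]2CC(C)=C3CC[C@H](C)[C@@H]3C[C@@H]2C(C)(C)O)ccc1O | target

Total step count: 16. Longest linear sequence: 16 steps (1 → 22); 2, 8 and 20 enter as commercial reactants.

Steps most likely to fail

Step 13 (key step). After the 1,2-shift the C10 cation may lose a proton from C9 or from the C10 methyl instead of from C1, giving alkene regioisomers, or it may be intercepted by the C7 ester carbonyl. The fallback sets out from 15 and comes back at 17. 15 is converted with MsCl/pyridine into methyl 1β-(methylsulfonyloxy)-8α-Bpin-4αH,5αH,7αH-12,13-dinoreudesman-11-oate F1. F1 is solvolysed in buffered aqueous acetone (CaCO3, 60 °C), so that the rearranged C10 cation is captured by water as methyl 10-hydroxy-8α-Bpin-12,13-dinorguaian-11-oate F2 (C10 epimers), alongside alkene isomers. Acid-catalysed dehydration and equilibration (p-TsOH cat., benzene, rt) then funnels this mixture to the most substituted alkene 17, which separates the skeletal shift from the placement of the double bond.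

Step 10. Hydrogen delivery to the tetrasubstituted C4=C5 alkene may be slow or incomplete, because the addition builds a 1,3-diaxial methyl pair; the catalyst may deactivate or the alkene may migrate. The fallback sets out from 12 and comes back at 14. 12 is first oxidised with Dess–Martin periodinane to methyl 1-oxo-8α-Bpin-7αH-12,13-dinoreudesm-4-en-11-oate F3. F3 is hydrogenated heterogeneously (PtO2, H2 at high pressure, EtOAc), where steric shielding of the β face by the axial C10 methyl alone directs syn addition to the α face and gives 14 directly, bypassing 13.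

Step 6. Transmetalation and reductive elimination at the hindered tetrasubstituted alkenyl triflate may be sluggish, with homocoupling or protonolysis of the ester-bearing allylzinc reagent taking over. The fallback sets out from 7 and comes back at 9. Negishi coupling of 7 with the sp3 reagent (3-methoxy-3-oxopropyl)zinc bromide (PdCl2(dppf), THF/NMP) gives methyl 3-[(5S,6R)-2,6-dimethyl-6-(prop-2-en-1-yl)-5-(triethylsilyloxy)cyclohex-1-en-1-yl]propanoate F4. Its lithium enolate (LiN(i-Pr)2, −78 °C) is aminomethylated with dimethylmethyleneiminium iodide to the Mannich base methyl 2-[(dimethylamino)methyl]-3-[(5S,6R)-2,6-dimethyl-6-(prop-2-en-1-yl)-5-(triethylsilyloxy)cyclohex-1-en-1-yl]propanoate F5. N-Methylation of F5 (MeI) and elimination with DBU install the α-methylene group of 9.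

Further compounds
F1 | step 13 | methyl 1β-(methylsulfonyloxy)-8α-Bpin-4αH,5αH,7αH-12,13-dinoreudesman-11-oate | CS(=O)(=O)O[C@@H]1CC[C@H](C)[C@@H]2C[C@H](C(=O)OC)[C@@H](B3OC(C)(C)C(C)(C)O3)C[C@@]12C
F2 | step 13 | methyl 10-hydroxy-8α-Bpin-12,13-dinorguaian-11-oate (C10 epimers) | CC1(C)OB(OC1(C)C)[C@H]1CC(C)(O)[C@@H]2CC[C@H](C)[C@@H]2C[C@@H]1C(=O)OC
F3 | step 10 | methyl 1-oxo-8α-Bpin-7αH-12,13-dinoreudesm-4-en-11-oate | CC1=C2C[C@H](C(=O)OC)[C@@H](B3OC(C)(C)C(C)(C)O3)C[C@@]2(C)C(=O)CC1
F4 | step 6 | methyl 3-[(5S,6R)-2,6-dimethyl-6-(prop-2-en-1-yl)-5-(triethylsilyloxy)cyclohex-1-en-1-yl]propanoate | C=CC[C@@]1(C)[C@@H](O[Si](CC)(CC)CC)CCC(C)=C1CCC(=O)OC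
F5 | step 6 | methyl 2-[(dimethylamino)methyl]-3-[(5S,6R)-2,6-dimethyl-6-(prop-2-en-1-yl)-5-(triethylsilyloxy)cyclohex-1-en-1-yl]propanoate | C=CC[C@@]1(C)[C@@H](O[Si](CC)(CC)CC)CCC(C)=C1CC(CN(C)C)C(=O)OC
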